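Everything rests on seeing the 3,3''-biflavanone as an all-trans head-to-head [2+2] photodimer of two 2'-hydroxychalcones in which the bond C2–C2'' has been exchanged for the two aryl ether bonds O1–C2 and O1''–C2''. In the key step a two-electron oxidation of the 4-hydroxyphenyl rings on C2 and C2'' (rings B and B'') opens the strained cyclobutane to a bis(para-quinone methide); the chelated ortho-hydroxyls of rings A and A'' then add, closing both pyranone rings and setting C2 and C2'' trans to C3 and C3'', whose configuration the cyclobutane delivers. The precursor is a trans-1,2-diaroyl-3,4-bis(4-hydroxyphenyl)cyclobutane, made by an enantioselective crossed [2+2] photocycloaddition.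

Key step: step 6

Remark on numbering: unprimed labels (O1, C2, C3, C4, rings A, B) belong to the 7-hydroxyflavanone half, double-primed labels to the 5,7-dihydroxyflavanone half; the same labels are used for the corresponding atoms of all precursors.

Assumption: with (S,S)-t-Bu-PyBox, that is 2,6-bis[(4S)-4-tert-butyl-4,5-dihydro-1,3-oxazol-2-yl]pyridine, the Sc(OTf)3 catalyst is taken to give the (1S,2S,3R,4R) cyclobutane 7 when a chalcone is the alkene partner; should a pilot run show the opposite sense, the (R,R)-ligand is used.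

Remark on stoichiometry: in the photocycloaddition the non-chelating chalcone is charged in fourfold excess over the chelating one and the unreacted part is recovered by chromatography; the reaction itself is a one-to-one addition in which every atom of both chalcones ends in the cyclobutane.

Step 1
Reactants: 1 1-[4-(benzyloxy)-2-hydroxyphenyl]ethan-1-one; 2 4-(methoxymethoxy)benzaldehyde
Product: 3 (E)-1-[4-(benzyloxy)-2-hydroxyphenyl]-3-[4-(methoxymethoxy)phenyl]prop-2-en-1-one
Conditions: aq. KOH, EtOH, rt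
Reagents that add atoms: none
Why: Claisen–Schmidt aldol condensation of a methyl ketone with a non-enolisable aldehyde should give the conjugated E-enone under thermodynamic control, the MOM and benzyl ethers being inert to hydroxide.

Step 2
Reactants: 4 1-[2,4-bis(benzyloxy)-6-hydroxyphenyl]ethan-1-one
Product: 5 1-[2,4-bis(benzyloxy)-6-(methoxymethoxy)phenyl]ethan-1-one
Conditions: NaH, MOMCl, DMF, 0 °C to rt
Reagents that add atoms: chloromethyl methyl ether, COCCl
Why: Williamson-type O-alkylation of the phenoxide generated with NaH masks the chelating ortho-hydroxyl as an acetal that survives base and is later removed by mild acid.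

Step 3
Reactants: 5 1-[2,4-bis(benzyloxy)-6-(methoxymethoxy)phenyl]ethan-1-one; 2 4-(methoxymethoxy)benzaldehyde
Product: 6 (E)-1-[2,4-bis(benzyloxy)-6-(methoxymethoxy)phenyl]-3-[4-(methoxymethoxy)phenyl]prop-2-en-1-one
Conditions: KOH, EtOH/THF, 40 °C
Reagents that add atoms: none
Why: Claisen–Schmidt condensation, which tolerates the doubly ortho-substituted aryl ketone, should give the E-enone with no free hydroxyl next to the carbonyl.

Step 4
Reactants: 3 (E)-1-[4-(benzyloxy)-2-hydroxyphenyl]-3-[4-(methoxymethoxy)phenyl]prop-2-en-1-one; 6 (E)-1-[2,4-bis(benzyloxy)-6-(methoxymethoxy)phenyl]-3-[4-(methoxymethoxy)phenyl]prop-2-en-1-one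
Product: 7 [4-(benzyloxy)-2-hydroxyphenyl]{(1S,2S,3R,4R)-2-[2,4-bis(benzyloxy)-6-(methoxymethoxy)benzoyl]-3,4-bis[4-(methoxymethoxy)phenyl]cyclobutyl}methanone (all-trans)
Conditions: Sc(OTf)3 (cat.), (S,S)-t-Bu-PyBox (cat.), Ru(bpy)3(PF6)2 (cat.), i-PrOAc/MeCN, blue LEDs, rt
Reagents that add atoms: none
Why: In this chiral-Lewis-acid-catalysed, triplet-sensitised crossed [2+2] enone–alkene photocycloaddition, an addition that loses no atom, only the chalcone chelated to the Sc(OTf)3/t-Bu-PyBox complex through its 2-hydroxyaryl ketone should be sensitised by Ru(bpy)3(PF6)2, the non-chelating chalcone present in excess should trap it head to head through the doubly benzylic 1,4-biradical that closes to the all-trans ring, and the ligand-shielded face of the bound chalcone should fix the absolute configuration of the aroyl-bearing carbons C3 and C3''.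

Step 5
Reactants: 7 [4-(benzyloxy)-2-hydroxyphenyl]{(1S,2S,3R,4R)-2-[2,4-bis(benzyloxy)-6-(methoxymethoxy)benzoyl]-3,4-bis[4-(methoxymethoxy)phenyl]cyclobutyl}methanone
Product: 8 [4-(benzyloxy)-2-hydroxyphenyl]{(1S,2S,3R,4R)-2-[2,4-bis(benzyloxy)-6-hydroxybenzoyl]-3,4-bis(4-hydroxyphenyl)cyclobutyl}methanone (all-trans)
Conditions: aq. HCl, MeOH/THF, 40 °C
Reagents that add atoms: none
Why: Acid-catalysed methanolysis of the three methoxymethyl acetals should free the two ring-B phenols and the second ortho-hydroxyl while leaving the benzyl ethers, the ketones and the all-trans (thermodynamically preferred) ring stereocentres untouched.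

Step 6
Reactants: 8 [4-(benzyloxy)-2-hydroxyphenyl]{(1S,2S,3R,4R)-2-[2,4-bis(benzyloxy)-6-hydroxybenzoyl]-3,4-bis(4-hydroxyphenyl)cyclobutyl}methanone
Product: 10 (2S,3R)-7-(benzyloxy)-3-[(2S,3R)-5,7-bis(benzyloxy)-2-(4-hydroxyphenyl)-4-oxo-3,4-dihydro-2H-chromen-3-yl]-2-(4-hydroxyphenyl)-2,3-dihydro-4H-chromen-4-one, via bis(para-quinone methide) 9 (not isolated)
Conditions: PhI(OAc)2 (one equivalent), (CF3)2CHOH/CH2Cl2, −40 °C to rt
Reagents that add atoms: none
Why: Proposed new method: PhI(OAc)2 should exchange a ligand for one of the two electron-rich 4-hydroxyphenyl OH groups of 8 (the chelated 2-acylphenols and the benzyl ethers are far harder to oxidise) and, as iodobenzene departs, the strained C2–C2'' ring bond, benzylic and para to a phenol on both sides, should fragment in a Grob-type manner to the bis(para-quinone methide) 9, an overall loss of only two hydrogens. The closest known reaction types are the oxidative ring opening of 1,2-diarylcyclobutanes bearing para-hydroxy groups to bis(quinone methide) equivalents that are captured by oxygen nucleophiles (tetrahydrofuran-lignan chemistry) and the hypervalent-iodine generation of para-quinone methides from 4-alkylphenols followed by intramolecular oxa-1,6-addition. Each pyranone ring then closes 6-exo-trig: the ortho-hydroxyl of each aroyl group, held in plane by its hydrogen bond to the ketone, adds to the exocyclic methide carbon C2 or C2'' and the phenol rearomatises. C3 and C3'' are not touched and carry the trans-diaroyl (S,S) relationship of the cyclobutane into the (3R,3''R) relationship of the product (the descriptor changes only through ligand priorities), while C2 and C2'' are set by these neighbours because in the chair-like transition state the 4-hydroxyphenyl group and the large substituent on C3 or C3'' both lie equatorial, giving the 2,3-trans rings. The step needs cleavage of C2–C2'' in place of C2–C3 (secured because only that mode leaves both termini stabilised by a 4-hydroxyphenyl ring) and phenol capture faster than tautomerisation of 9 to the 4-hydroxychalcones or 5-exo capture by the distal carbonyl oxygen, for which the base-free, weakly acidic fluoroalcohol medium and the pre-organised chelated hydroxyls are relied on.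

Step 7
Reactants: 10 (2S,3R)-7-(benzyloxy)-3-[(2S,3R)-5,7-bis(benzyloxy)-2-(4-hydroxyphenyl)-4-oxo-3,4-dihydro-2H-chromen-3-yl]-2-(4-hydroxyphenyl)-2,3-dihydro-4H-chromen-4-one
Product: 11 (2S,3R)-3-[(2S,3R)-5,7-dihydroxy-2-(4-hydroxyphenyl)-4-oxo-3,4-dihydro-2H-chromen-3-yl]-7-hydroxy-2-(4-hydroxyphenyl)-2,3-dihydro-4H-chromen-4-one
Conditions: H2 (balloon), Pd/C, EtOAc/MeOH, rt
Reagents that add atoms: none
Why: Heterogeneous hydrogenolysis of the three benzyl aryl ethers should be faster than reduction of the hydrogen-bonded aryl ketones or of the benzylic O1–C2 bonds at atmospheric pressure, and it creates no stereocentre.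

Compound list
1 | 1-[4-(benzyloxy)-2-hydroxyphenyl]ethan-1-one | CC(=O)c1ccc(OCc2ccccc2)cc1O | starting material
2 | 4-(methoxymethoxy)benzaldehyde | COCOc1ccc(C=O)cc1 | starting material
3 | (E)-1-[4-(benzyloxy)-2-hydroxyphenyl]-3-[4-(methoxymethoxy)phenyl]prop-2-en-1-one | O=C(/C=C/c1ccc(OCOC)cc1)c1ccc(OCc2ccccc2)cc1O | intermediate
4 | 1-[2,4-bis(benzyloxy)-6-hydroxyphenyl]ethan-1-one | CC(=O)c1c(O)cc(OCc2ccccc2)cc1OCc1ccccc1 | starting material
5 | 1-[2,4-bis(benzyloxy)-6-(methoxymethoxy)phenyl]ethan-1-one | CC(=O)c1c(OCOC)cc(OCc2ccccc2)cc1OCc1ccccc1 | intermediate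
6 | (E)-1-[2,4-bis(benzyloxy)-6-(methoxymethoxy)phenyl]-3-[4-(methoxymethoxy)phenyl]prop-2-en-1-one | O=C(/C=C/c1ccc(OCOC)cc1)c1c(OCOC)cc(OCc2ccccc2)cc1OCc1ccccc1 | intermediate
7 | [4-(benzyloxy)-2-hydroxyphenyl]{(1S,2S,3R,4R)-2-[2,4-bis(benzyloxy)-6-(methoxymethoxy)benzoyl]-3,4-bis[4-(methoxymethoxy)phenyl]cyclobutyl}methanone, all-trans | O=C(c1ccc(OCc2ccccc2)cc1O)[C@@H]1[C@@H](C(=O)c2c(OCOC)cc(OCc3ccccc3)cc2OCc2ccccc2)[C@H](c2ccc(OCOC)cc2)[C@H]1c1ccc(OCOC)cc1 | intermediate
8 | [4-(benzyloxy)-2-hydroxyphenyl]{(1S,2S,3R,4R)-2-[2,4-bis(benzyloxy)-6-hydroxybenzoyl]-3,4-bis(4-hydroxyphenyl)cyclobutyl}methanone, all-trans | O=C(c1ccc(OCc2ccccc2)cc1O)[C@@H]1[C@@H](C(=O)c2c(O)cc(OCc3ccccc3)cc2OCc2ccccc2)[C@H](c2ccc(O)cc2)[C@H]1c1ccc(O)cc1 | intermediate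
9 | (2S,3S)-1-[4-(benzyloxy)-2-hydroxyphenyl]-4-[2,4-bis(benzyloxy)-6-hydroxyphenyl]-2,3-bis[(4-oxocyclohexa-2,5-dien-1-ylidene)methyl]butane-1,4-dione | O=C1C=CC(=C[C@H](C(=O)c2ccc(OCc3ccccc3)cc2O)[C@@H](C(=O)c2c(O)cc(OCc3ccccc3)cc2OCc2ccccc2)C=C2C=CC(=O)C=C2)C=C1 | intermediate
10 | (2S,3R)-7-(benzyloxy)-3-[(2S,3R)-5,7-bis(benzyloxy)-2-(4-hydroxyphenyl)-4-oxo-3,4-dihydro-2H-chromen-3-yl]-2-(4-hydroxyphenyl)-2,3-dihydro-4H-chromen-4-one | O=C1c2ccc(OCc3ccccc3)cc2O[C@H](c2ccc(O)cc2)[C@H]1[C@H]1C(=O)c2c(OCc3ccccc3)cc(OCc3ccccc3)cc2O[C@@H]1c1ccc(O)cc1 | intermediate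
11 | (2S,3R)-3-[(2S,3R)-5,7-dihydroxy-2-(4-hydroxyphenyl)-4-oxo-3,4-dihydro-2H-chromen-3-yl]-7-hydroxy-2-(4-hydroxyphenyl)-2,3-dihydro-4H-chromen-4-one | O=C1c2ccc(O)cc2O[C@H](c2ccc(O)cc2)[C@H]1[C@H]1C(=O)c2c(O)cc(O)cc2O[C@@H]1c1ccc(O)cc1 | target

Total step count: 7
Longest linear sequence: 6 steps (steps 2, 3, 4, 5, 6, 7)

Steps most likely to fail

1. Step 6 (proposed new method). What may go wrong: fragmentation of the four-membered ring may lag behind simple para-dearomatisation of the oxidised phenol; the opened quinone methides may tautomerise to 4-hydroxychalcones before the phenols add, which would erase the C3/C3'' configuration; capture by the distal carbonyl oxygen or over-oxidation of the product phenols may compete. Fallback with known chemistry, setting out from 1 and 5 and returning at 10: the enolate of 5 (LiN(SiMe3)2, THF, −78 °C) is brominated with NBS to 2-bromo-1-[2,4-bis(benzyloxy)-6-(methoxymethoxy)phenyl]ethan-1-one F1. The dianion of 1, formed with excess LiN(SiMe3)2, is alkylated with F1 to the 1,4-diketone 1-[4-(benzyloxy)-2-hydroxyphenyl]-4-[2,4-bis(benzyloxy)-6-(methoxymethoxy)phenyl]butane-1,4-dione F2. Double Claisen–Schmidt condensation of F2 with 2 (KOH, EtOH) should give (2E,3E)-1-[4-(benzyloxy)-2-hydroxyphenyl]-4-[2,4-bis(benzyloxy)-6-(methoxymethoxy)phenyl]-2,3-bis[4-(methoxymethoxy)benzylidene]butane-1,4-dione F3. Acid removal of the three MOM groups (HCl, MeOH) should give (2E,3E)-1-[4-(benzyloxy)-2-hydroxyphenyl]-4-[2,4-bis(benzyloxy)-6-hydroxyphenyl]-2,3-bis(4-hydroxybenzylidene)butane-1,4-dione F4. Its double intramolecular oxa-Michael addition (NaOAc, EtOH, reflux) closes both pyranone rings under thermodynamic 2,3-trans control. The diastereomer with like halves is separated from the unlike one by chromatography and resolved by preparative HPLC on a chiral stationary phase to give 10.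

2. Step 4. What may go wrong: homodimerisation of the sensitised chalcone instead of cross-addition, head-to-tail addition, cis ring closure, or weak facial discrimination by the catalyst when the alkene partner is an enone. Fallback, setting out from 3, 4 and 2 and returning at 8: a temporary silicon tether makes the cycloaddition intramolecular. 4 and 2 are condensed (KOH, EtOH) to (E)-1-[2,4-bis(benzyloxy)-6-hydroxyphenyl]-3-[4-(methoxymethoxy)phenyl]prop-2-en-1-one F5. 3 is silylated with excess i-Pr2SiCl2 (imidazole, CH2Cl2) to (E)-1-[4-(benzyloxy)-2-{[chlorodi(propan-2-yl)silyl]oxy}phenyl]-3-[4-(methoxymethoxy)phenyl]prop-2-en-1-one F6. F6 is joined to F5 (imidazole, DMF) to give the mixed bis(aryloxy)di(propan-2-yl)silane that bridges the ortho-oxygens of the two chalcones F7. Sensitised intramolecular [2+2] photocycloaddition (thioxanthen-9-one, 405 nm, dilute MeCN) should give the racemic silicon-bridged all-trans cyclobutane F8, equilibrated with DBU if the aroyl groups emerge cis. HCl in MeOH then removes the tether and the MOM groups, and racemic 8 is resolved by preparative chiral HPLC to give 8.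

3. Step 7. What may go wrong: hydrogenolytic opening of the benzylic O1–C2 and O1''–C2'' bonds or reduction of the aryl ketones during debenzylation. Fallback, setting out from 10 and returning at 11: non-reductive Lewis-acid dealkylation with BCl3 and pentamethylbenzene as benzyl-cation scavenger (CH2Cl2, −78 °C) should cleave the three benzyl ethers without hydrogen and without opening the pyranone rings; it makes no new compound on the way.

Further compounds
F1 | step 6 | 2-bromo-1-[2,4-bis(benzyloxy)-6-(methoxymethoxy)phenyl]ethan-1-one | O=C(CBr)c1c(OCOC)cc(OCc2ccccc2)cc1OCc1ccccc1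
F2 | step 6 | 1-[4-(benzyloxy)-2-hydroxyphenyl]-4-[2,4-bis(benzyloxy)-6-(methoxymethoxy)phenyl]butane-1,4-dione | O=C(CCC(=O)c1c(OCOC)cc(OCc2ccccc2)cc1OCc1ccccc1)c1ccc(OCc2ccccc2)cc1O
F3 | step 6 | (2E,3E)-1-[4-(benzyloxy)-2-hydroxyphenyl]-4-[2,4-bis(benzyloxy)-6-(methoxymethoxy)phenyl]-2,3-bis[4-(methoxymethoxy)benzylidene]butane-1,4-dione | O=C(c1ccc(OCc2ccccc2)cc1O)/C(=C/c1ccc(OCOC)cc1)/C(=C\c1ccc(OCOC)cc1)C(=O)c1c(OCOC)cc(OCc2ccccc2)cc1OCc1ccccc1
F4 | step 6 | (2E,3E)-1-[4-(benzyloxy)-2-hydroxyphenyl]-4-[2,4-bis(benzyloxy)-6-hydroxyphenyl]-2,3-bis(4-hydroxybenzylidene)butane-1,4-dione | O=C(c1ccc(OCc2ccccc2)cc1O)/C(=C/c1ccc(O)cc1)/C(=C\c1ccc(O)cc1)C(=O)c1c(O)cc(OCc2ccccc2)cc1OCc1ccccc1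
F5 | step 4 | (E)-1-[2,4-bis(benzyloxy)-6-hydroxyphenyl]-3-[4-(methoxymethoxy)phenyl]prop-2-en-1-one | O=C(/C=C/c1ccc(OCOC)cc1)c1c(O)cc(OCc2ccccc2)cc1OCc1ccccc1
F6 | step 4 | (E)-1-[4-(benzyloxy)-2-{[chlorodi(propan-2-yl)silyl]oxy}phenyl]-3-[4-(methoxymethoxy)phenyl]prop-2-en-1-one | CC(C)[Si](Cl)(Oc1cc(OCc2ccccc2)ccc1C(=O)/C=C/c1ccc(OCOC)cc1)C(C)C
F7 | step 4 | bis(aryloxy)di(propan-2-yl)silane linking the 2'-oxygen of chalcone 3 and the 6'-oxygen of chalcone F5 | CC(C)[Si](Oc1cc(OCc2ccccc2)ccc1C(=O)/C=C/c1ccc(OCOC)cc1)(Oc1cc(OCc2ccccc2)cc(OCc2ccccc2)c1C(=O)/C=C/c1ccc(OCOC)cc1)C(C)C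
F8 | step 4 | silicon-bridged all-trans cyclobutane, the O,O'-di(propan-2-yl)silanediyl derivative of the 2'-hydroxy analogue of 7, racemic (one enantiomer drawn) | CC(C)[Si]1(C(C)C)Oc2cc(OCc3ccccc3)ccc2C(=O)[C@H]2[C@H](c3ccc(OCOC)cc3)[C@@H](c3ccc(OCOC)cc3)[C@@H]2C(=O)c2c(O1)cc(OCc3ccccc3)cc2OCc2ccccc2
F0 | step 7 | none | none
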